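**Retrosynthetic overview**

1. The C8–C9 bond is made last, by B-alkyl Suzuki–Miyaura coupling of a bicyclic C9 enol triflate with the 9-BBN adduct of a 6-vinyl-1,2-dioxane propanoate.
2. The enol triflate comes from a cis-fused C13-silyloxy vinylogous ester by carbonyl transposition C11→C9, conjugate reduction/triflation and only then reductive allylic transposition (C13–O, C14=C15 → C13=C14), so the C13 alcohol is never β to a ketone.
3. Key disconnection, ring B: the cis C12–C17 ring fusion and the C13=C14 alkene, beside a ring A that already holds C18 (CMe2), the C10 methyl and a C9 oxygen, are the retron of a [4+2] on the C12=C17 alkene of 3-methoxy-2,4,4-trimethylcyclohexa-2,5-dienone with a 1-silyloxy-2-methylbutadiene.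
4. The dioxane takes C2/C3 from an Evans syn-aldol and C6 from Sharpless epoxidation followed by inverting perhydrolysis; the ring closes by inverting 6-exo SN2 of the C6 hydroperoxide at C3, and the vinyl group comes from glycol cleavage and Wittig methylenation.
5. Ring order: ring A (commercial dione), then ring B (Diels–Alder); the 1,2-dioxane is built separately and joined last.

Key step: step 5

Numbering used: C1 ester carbon, C2, dioxane carbons C3–C6, C7, C8, ring A C9=C10, C11, C12, C17, C18 (CMe2), ring B C12–C17.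

Assumption: the (R)-configured catalyst in step 5 is assigned from the α-C–H···O binding model for enone dienophiles; the antipodal catalyst is equally available and would be taken if the facial sense proved opposite.

**Route**

Step 1
Reactants: 1 4,4-dimethylcyclohexane-1,3-dione; 2 iodomethane
Product: 3 2,4,4-trimethylcyclohexane-1,3-dione
Conditions: MeI, NaOH, H2O/1,4-dioxane, reflux
Reagents that add atoms: none
Why: C-alkylation of the cyclic 1,3-diketone enolate in a protic medium, where hydrogen bonding to the enolate oxygens favours attack through carbon, should give the 2-methyl dione.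

Step 2
Reactants: 3 2,4,4-trimethylcyclohexane-1,3-dione
Product: 4 3-methoxy-2,4,4-trimethylcyclohex-2-en-1-one
Conditions: Me2SO4, K2CO3, acetone, reflux; chromatography
Reagents that add atoms: dimethyl sulfate, COS(=O)(=O)OC
Why: O-alkylation of the potassium enolate with a hard electrophile should give both vinylogous esters, of which 4 (methoxy carbon next to CMe2, carbonyl remote) is separated, while the less hindered isomer, expected to predominate, is hydrolysed back to 3 and recycled.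

Step 3
Reactants: 4 3-methoxy-2,4,4-trimethylcyclohex-2-en-1-one
Product: 8 3-methoxy-2,4,4-trimethylcyclohexa-2,5-dien-1-one, via lithium dienolate 5 (not isolated), via phenylselenide 6 (not isolated), via selenoxide 7 (not isolated)
Conditions: LDA, THF, −78 °C; PhSeCl, −78 °C; then 30% H2O2, pyridine, CH2Cl2, 0 °C → rt
Reagents that add atoms: none
Why: Kinetic α′-deprotonation of the vinylogous ester, selenenylation and selenoxide syn-elimination (Reich dehydrogenation) should install the C12=C17 alkene, the only direction open because C18 is quaternary.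

Step 4
Reactants: 9 tiglic aldehyde, (2E)-2-methylbut-2-enal
Product: 10 tert-butyl(dimethyl){[(1E)-2-methylbuta-1,3-dien-1-yl]oxy}silane
Conditions: TBSOTf, Et3N, Et2O, 0 °C → rt
Reagents that add atoms: tert-butyldimethylsilyl trifluoromethanesulfonate, CC(C)(C)[Si](C)(C)OS(=O)(=O)C(F)(F)F
Why: Silyl dienol ether formation by soft enolisation (γ-deprotonation of the silyl-activated enal from its s-trans conformer) should give the (1E)-diene with oxygen trans to the vinyl group.

Step 5
Reactants: 8 3-methoxy-2,4,4-trimethylcyclohexa-2,5-dien-1-one; 10 tert-butyl(dimethyl){[(1E)-2-methylbuta-1,3-dien-1-yl]oxy}silane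
Product: 11 (4aS,8S,8aS)-8-[(tert-butyldimethylsilyl)oxy]-3-methoxy-2,4,4,7-tetramethyl-4a,5,8,8a-tetrahydronaphthalen-1(4H)-one
Conditions: (R)-o-tolyl-oxazaborolidine (20 mol%), Tf2NH (18 mol%), 10 (2 equiv), CH2Cl2, −78 → −20 °C; Et3N quench
Reagents that add atoms: none
Why: The cationic boron of the oxazaborolidinium should bind the C11 carbonyl oxygen on the lone pair syn to C12–H and lower the LUMO of the C12=C17 alkene, which then undergoes a concerted, asynchronous Diels–Alder reaction in which the unsubstituted diene terminus bonds to the β-carbon C17 ahead of the oxygen-bearing terminus bonding to C12; the closest known reaction type is the oxazaborolidinium-catalysed enantioselective Diels–Alder reaction of cyclic enones, quinones and quinone monoketals with silyloxydienes. Ring B closes in this one suprafacial [4+2] cycloaddition, both new bonds (C12–C13 and C16–C17) forming on the same face of the planar ring A, which makes the ring fusion cis. C12 and C17 are set in the absolute sense by the catalyst, whose phenyl group covers one face of the bound dienone so that the diene adds to the open face. C13 is set by the endo transition state, in which the outside silyloxy group of the (E)-diene lies under ring A and ends cis to the C12–C11 bond. The step needs site selectivity for C12=C17 over C9=C10 and ortho regiochemistry: the first follows because C9=C10 is tetrasubstituted and donor-substituted, the second from the polarisation of the diene by its oxygen. The C9 methoxy group, flanked by the C10 methyl and C18 Me2, is twisted out of conjugation, which should limit its deactivating effect on the C11 carbonyl.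

Step 6
Reactants: 11 (4aS,8S,8aS)-8-[(tert-butyldimethylsilyl)oxy]-3-methoxy-2,4,4,7-tetramethyl-4a,5,8,8a-tetrahydronaphthalen-1(4H)-one
Product: 13 (4aS,5S,8aS)-5-[(tert-butyldimethylsilyl)oxy]-1,1,3,6-tetramethyl-4a,5,8,8a-tetrahydronaphthalen-2(1H)-one, via hydroxy enol ether 12 (not isolated)
Conditions: DIBAL-H, toluene, −78 °C; then 1 M HCl, THF, 0 °C
Reagents that add atoms: water, O
Why: Stork–Danheiser transposition, in which 1,2-reduction at C11 followed by acid-mediated ionisation and hydrolysis of the enol ether should move the carbonyl to C9 and the alkene to C10=C11 without disturbing C12.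

Step 7
Reactants: 13 (4aS,5S,8aS)-5-[(tert-butyldimethylsilyl)oxy]-1,1,3,6-tetramethyl-4a,5,8,8a-tetrahydronaphthalen-2(1H)-one
Product: 15 (4aS,5S,8aS)-5-[(tert-butyldimethylsilyl)oxy]-1,1,3,6-tetramethyl-1,4,4a,5,8,8a-hexahydronaphthalen-2-yl trifluoromethanesulfonate, via lithium enolate 14 (not isolated)
Conditions: L-Selectride, THF, −78 °C; then PhNTf2, −78 → 0 °C
Reagents that add atoms: N-phenylbis(trifluoromethanesulfonimide), FC(F)(F)S(=O)(=O)N(c1ccccc1)S(=O)(=O)C(F)(F)F
Why: Conjugate hydride reduction of the β-unsubstituted enone, whose carbonyl is shielded by C18 Me2, should give the C9–C10 enolate regiospecifically, and O-triflation traps it as the tetrasubstituted enol triflate.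

Step 8
Reactants: 15 (4aS,5S,8aS)-5-[(tert-butyldimethylsilyl)oxy]-1,1,3,6-tetramethyl-1,4,4a,5,8,8a-hexahydronaphthalen-2-yl trifluoromethanesulfonate
Product: 16 (4aS,5S,8aS)-5-hydroxy-1,1,3,6-tetramethyl-1,4,4a,5,8,8a-hexahydronaphthalen-2-yl trifluoromethanesulfonate
Conditions: HF·pyridine, pyridine/THF, 0 °C → rt
Reagents that add atoms: none
Why: Desilylation with buffered HF should free the C13 allylic alcohol while sparing the enol triflate, which is sensitive to basic fluoride.

Step 9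
Reactants: 16 (4aS,5S,8aS)-5-hydroxy-1,1,3,6-tetramethyl-1,4,4a,5,8,8a-hexahydronaphthalen-2-yl trifluoromethanesulfonate
Product: 19 (4aR,8aS)-1,1,3,6-tetramethyl-1,4,4a,7,8,8a-hexahydronaphthalen-2-yl trifluoromethanesulfonate, via sulfonylhydrazine 17 (not isolated), via allylic diazene 18 (not isolated)
Conditions: o-nitrobenzenesulfonylhydrazide (NBSH), PPh3, DEAD, N-methylmorpholine, −30 °C; then 23 °C
Reagents that add atoms: none
Why: Myers reductive allylic transposition, in which Mitsunobu displacement at C13 with inversion, loss of sulfinic acid and retro-ene extrusion of N2 should deliver hydrogen to C15 and place the alkene at C13=C14, the carbinol no longer being β to a carbonyl and so not open to E1cB dehydration.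

Step 10
Reactants: 20 geranyl acetate, (2E)-3,7-dimethylocta-2,6-dien-1-yl acetate
Product: 22 (2E)-3-methyl-6-oxohex-2-en-1-yl acetate, via ozonide 21 (not isolated)
Conditions: O3 (1 equiv), CH2Cl2, −78 °C; then Me2S, −78 °C → rt
Reagents that add atoms: ozone, [O-][O+]=O
Why: Ozonolysis should be selective for the electron-rich 6,7-alkene because the 2,3-alkene is deactivated by the allylic acetoxy group.

Step 11
Reactants: 22 (2E)-3-methyl-6-oxohex-2-en-1-yl acetate; 23 (4R)-4-benzyl-3-propanoyl-1,3-oxazolidin-2-one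
Product: 26 (4R)-3-[(2R,3S,6E)-8-acetoxy-3-hydroxy-2,6-dimethyloct-6-enoyl]-4-benzyl-1,3-oxazolidin-2-one, via boron enolate 24 (not isolated), via boron aldolate 25 (not isolated)
Conditions: 23, Bu2BOTf, iPr2NEt, CH2Cl2, −78 → 0 °C; then 22, −78 → 0 °C; pH 7 buffer, MeOH, 30% H2O2, 0 °C
Reagents that add atoms: none
Why: Evans syn-aldol reaction, in which the (Z)-boron enolate reacts through a Zimmerman–Traxler chair with the auxiliary benzyl group shielding one enolate face, should set C2 (R) and C3 (S) in the 2,3-syn relationship.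

Step 12
Reactants: 26 (4R)-3-[(2R,3S,6E)-8-acetoxy-3-hydroxy-2,6-dimethyloct-6-enoyl]-4-benzyl-1,3-oxazolidin-2-one
Product: 27 (2E,6S,7S)-6,8-dihydroxy-3,7-dimethyloct-2-en-1-yl acetate
Conditions: NaBH4, THF/H2O, 0 °C → rt
Reagents that add atoms: none
Why: Reductive removal of the auxiliary by borohydride attack on the activated imide carbonyl should give the primary alcohol, the far less electrophilic allylic acetate being expected to survive.

Step 13
Reactants: 27 (2E,6S,7S)-6,8-dihydroxy-3,7-dimethyloct-2-en-1-yl acetate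
Product: 28 (2E,6S,7S)-8-[(tert-butyldiphenylsilyl)oxy]-6-hydroxy-3,7-dimethyloct-2-en-1-yl acetate
Conditions: TBDPSCl, imidazole, CH2Cl2, 0 °C
Reagents that add atoms: tert-butyl(chloro)diphenylsilane, CC(C)(C)[Si](Cl)(c1ccccc1)c1ccccc1
Why: Silylation with the bulky chlorosilane should be selective for the primary C1 hydroxyl over the secondary C3 hydroxyl.

Step 14
Reactants: 28 (2E,6S,7S)-8-[(tert-butyldiphenylsilyl)oxy]-6-hydroxy-3,7-dimethyloct-2-en-1-yl acetate
Product: 29 (2E,6S,7S)-8-[(tert-butyldiphenylsilyl)oxy]-3,7-dimethyl-6-[(methylsulfonyl)oxy]oct-2-en-1-yl acetate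
Conditions: MsCl, Et3N, CH2Cl2, −10 °C
Reagents that add atoms: methanesulfonyl chloride, CS(=O)(=O)Cl
Why: Sulfonylation with retention turns the C3 hydroxyl into a leaving group, and with C1 held at the alcohol oxidation level there is no acidic C2–H through which it could be lost by E1cB.

Step 15
Reactants: 29 (2E,6S,7S)-8-[(tert-butyldiphenylsilyl)oxy]-3,7-dimethyl-6-[(methylsulfonyl)oxy]oct-2-en-1-yl acetate
Product: 30 (2S,3S,6E)-1-[(tert-butyldiphenylsilyl)oxy]-8-hydroxy-2,6-dimethyloct-6-en-3-yl methanesulfonate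
Conditions: K2CO3 (cat.), MeOH, 0 °C
Reagents that add atoms: none
Why: Transesterification of the acetate with methanol should free the allylic alcohol, the secondary mesylate and the silyl ether being inert to carbonate in cold methanol.

Step 16
Reactants: 30 (2S,3S,6E)-1-[(tert-butyldiphenylsilyl)oxy]-8-hydroxy-2,6-dimethyloct-6-en-3-yl methanesulfonate
Product: 31 (2S,3S)-1-[(tert-butyldiphenylsilyl)oxy]-5-[(2R,3R)-3-(hydroxymethyl)-2-methyloxiran-2-yl]-2-methylpentan-3-yl methanesulfonate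
Conditions: Ti(OiPr)4, D-(−)-diethyl tartrate, t-BuOOH, 4 Å MS, CH2Cl2, −20 °C
Reagents that add atoms: tert-butyl hydroperoxide, CC(C)(C)OO
Why: Sharpless asymmetric epoxidation with D-(−)-tartrate should deliver oxygen to the face of the (E)-allylic alcohol that gives the (2R,3R)-epoxide, reagent control overriding the remote stereocentres.

Step 17
Reactants: 31 (2S,3S)-1-[(tert-butyldiphenylsilyl)oxy]-5-[(2R,3R)-3-(hydroxymethyl)-2-methyloxiran-2-yl]-2-methylpentan-3-yl methanesulfonate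
Product: 32 (2S,3S,6S,7R)-1-[(tert-butyldiphenylsilyl)oxy]-6-hydroperoxy-7,8-dihydroxy-2,6-dimethyloctan-3-yl methanesulfonate
Conditions: H2O2 (anhydrous, Et2O), phosphomolybdic acid (cat.), Et2O, 0 °C → rt
Reagents that add atoms: hydrogen peroxide, OO
Why: Acid-catalysed perhydrolysis of the trisubstituted epoxide should open it at the tertiary carbon C6 with inversion, which sets the C6 peroxy stereocentre.

Step 18
Reactants: 32 (2S,3S,6S,7R)-1-[(tert-butyldiphenylsilyl)oxy]-6-hydroperoxy-7,8-dihydroxy-2,6-dimethyloctan-3-yl methanesulfonate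
Product: 33 (1R)-1-[(3S,6R)-6-{(2S)-1-[(tert-butyldiphenylsilyl)oxy]propan-2-yl}-3-methyl-1,2-dioxan-3-yl]ethane-1,2-diol
Conditions: KOtBu (1.05 equiv), 18-crown-6 (cat.), THF, −20 → 0 °C
Reagents that add atoms: none
Why: Intramolecular SN2 alkylation of the peroxy anion (the hydroperoxide being the only OH acidic enough for one equivalent of base) should displace the C3 mesylate in a 6-exo-tet closure with inversion, forming the 1,2-dioxane and setting C3.

Step 19
Reactants: 33 (1R)-1-[(3S,6R)-6-{(2S)-1-[(tert-butyldiphenylsilyl)oxy]propan-2-yl}-3-methyl-1,2-dioxan-3-yl]ethane-1,2-diol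
Product: 34 (3S,6R)-6-{(2S)-1-[(tert-butyldiphenylsilyl)oxy]propan-2-yl}-3-methyl-1,2-dioxane-3-carbaldehyde
Conditions: NaIO4, THF/H2O, 0 °C → rt
Reagents that add atoms: none
Why: Malaprade glycol cleavage should give the aldehyde on the quaternary C6, which cannot epimerise, under conditions that leave a dialkyl peroxide untouched.

Step 20
Reactants: 34 (3S,6R)-6-{(2S)-1-[(tert-butyldiphenylsilyl)oxy]propan-2-yl}-3-methyl-1,2-dioxane-3-carbaldehyde
Product: 35 tert-butyl{(2S)-2-[(3R,6S)-6-ethenyl-6-methyl-1,2-dioxan-3-yl]propoxy}diphenylsilane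
Conditions: Ph3PCH3Br, KHMDS, THF, 0 °C; then 34, −78 → 0 °C
Reagents that add atoms: methyltriphenylphosphonium bromide, [Br-].C[P+](c1ccccc1)(c1ccccc1)c1ccccc1
Why: Wittig methylenation should install the vinyl group, the ylide adding to the aldehyde far faster than it attacks the dialkyl peroxide at low temperature.

Step 21
Reactants: 35 tert-butyl{(2S)-2-[(3R,6S)-6-ethenyl-6-methyl-1,2-dioxan-3-yl]propoxy}diphenylsilane
Product: 36 (2S)-2-[(3R,6S)-6-ethenyl-6-methyl-1,2-dioxan-3-yl]propan-1-ol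
Conditions: TBAF, AcOH, THF, rt
Reagents that add atoms: none
Why: Fluoride-mediated desilylation under acetic acid buffering should free the C1 alcohol without base-induced damage to the peroxide.

Step 22
Reactants: 36 (2S)-2-[(3R,6S)-6-ethenyl-6-methyl-1,2-dioxan-3-yl]propan-1-ol
Product: 38 (2R)-2-[(3R,6S)-6-ethenyl-6-methyl-1,2-dioxan-3-yl]propanoic acid, via aldehyde 37 (not isolated)
Conditions: TEMPO (cat.), PhI(OAc)2, MeCN/H2O, rt
Reagents that add atoms: water, O
Why: Oxoammonium (TEMPO) oxidation through the aldehyde hydrate should give the acid under near-neutral conditions that avoid β-elimination of the peroxide and epimerisation at C2.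

Step 23
Reactants: 38 (2R)-2-[(3R,6S)-6-ethenyl-6-methyl-1,2-dioxan-3-yl]propanoic acid
Product: 39 methyl (2R)-2-[(3R,6S)-6-ethenyl-6-methyl-1,2-dioxan-3-yl]propanoate
Conditions: TMSCHN2, MeOH/toluene, 0 °C
Reagents that add atoms: (trimethylsilyl)diazomethane, C[Si](C)(C)C=[N+]=[N-]
Why: Diazoalkane esterification of the carboxylic acid proceeds without base and so should not open the β-peroxy ester.

Step 24
Reactants: 39 methyl (2R)-2-[(3R,6S)-6-ethenyl-6-methyl-1,2-dioxan-3-yl]propanoate; 19 (4aR,8aS)-1,1,3,6-tetramethyl-1,4,4a,7,8,8a-hexahydronaphthalen-2-yl trifluoromethanesulfonate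
Product: 41 methyl (2R)-2-[(3R,6R)-6-methyl-6-{2-[(4aR,8aS)-1,1,3,6-tetramethyl-1,4,4a,7,8,8a-hexahydronaphthalen-2-yl]ethyl}-1,2-dioxan-3-yl]propanoate, via alkylborane 40 (not isolated)
Conditions: 39, 9-BBN, THF, 0 °C → rt; then 19, Pd(dppf)Cl2 (10 mol%), AsPh3, aq. K3PO4, DMF, rt → 40 °C
Reagents that add atoms: none
Why: B-alkyl Suzuki–Miyaura coupling, in which anti-Markovnikov hydroboration puts boron on C8 and palladium-catalysed coupling with the enol triflate forms C8–C9 with the alkene fixed at C9=C10, should give the target without creating or disturbing a stereocentre.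

**Compound list**

1 | 4,4-dimethylcyclohexane-1,3-dione | CC1(C)CCC(=O)CC1=O | starting material
2 | iodomethane | CI | starting material
3 | 2,4,4-trimethylcyclohexane-1,3-dione | CC1C(=O)CCC(C)(C)C1=O | intermediate
4 | 3-methoxy-2,4,4-trimethylcyclohex-2-en-1-one | COC1=C(C)C(=O)CCC1(C)C | intermediate
5 | lithium 5-methoxy-4,4,6-trimethylcyclohexa-1,5-dien-1-olate | [Li+].COC1=C(C)C([O-])=CCC1(C)C | intermediate (not isolated)
6 | 3-methoxy-2,4,4-trimethyl-6-(phenylselanyl)cyclohex-2-en-1-one (racemic) | COC1=C(C)C(=O)C([Se]c2ccccc2)CC1(C)C | intermediate (not isolated)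
7 | 3-methoxy-2,4,4-trimethyl-6-(phenylseleninyl)cyclohex-2-en-1-one | COC1=C(C)C(=O)C([Se](=O)c2ccccc2)CC1(C)C | intermediate (not isolated)
8 | 3-methoxy-2,4,4-trimethylcyclohexa-2,5-dien-1-one | COC1=C(C)C(=O)C=CC1(C)C | intermediate
9 | tiglic aldehyde, (2E)-2-methylbut-2-enal | C/C=C(\C)C=O | starting material
10 | tert-butyl(dimethyl){[(1E)-2-methylbuta-1,3-dien-1-yl]oxy}silane | C=C/C(C)=C/O[Si](C)(C)C(C)(C)C | intermediate
11 | (4aS,8S,8aS)-8-[(tert-butyldimethylsilyl)oxy]-3-methoxy-2,4,4,7-tetramethyl-4a,5,8,8a-tetrahydronaphthalen-1(4H)-one | COC1=C(C)C(=O)[C@@H]2[C@H](O[Si](C)(C)C(C)(C)C)C(C)=CC[C@@H]2C1(C)C | intermediate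
12 | 8-[(tert-butyldimethylsilyl)oxy]-3-methoxy-2,4,4,7-tetramethyl-1,4,4a,5,8,8a-hexahydronaphthalen-1-ol, ring fusion and C8 as in 11, both C1 epimers | COC1=C(C)C(O)[C@@H]2[C@H](O[Si](C)(C)C(C)(C)C)C(C)=CC[C@@H]2C1(C)C | intermediate (not isolated)
13 | (4aS,5S,8aS)-5-[(tert-butyldimethylsilyl)oxy]-1,1,3,6-tetramethyl-4a,5,8,8a-tetrahydronaphthalen-2(1H)-one | O=C1C(C)=C[C@@H]2[C@H](O[Si](C)(C)C(C)(C)C)C(C)=CC[C@@H]2C1(C)C | intermediate
14 | lithium (4aS,5S,8aS)-5-[(tert-butyldimethylsilyl)oxy]-1,1,3,6-tetramethyl-1,4,4a,5,8,8a-hexahydronaphthalen-2-olate | [Li+].[O-]C1=C(C)C[C@@H]2[C@H](O[Si](C)(C)C(C)(C)C)C(C)=CC[C@@H]2C1(C)C | intermediate (not isolated)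
15 | (4aS,5S,8aS)-5-[(tert-butyldimethylsilyl)oxy]-1,1,3,6-tetramethyl-1,4,4a,5,8,8a-hexahydronaphthalen-2-yl trifluoromethanesulfonate | FC(F)(F)S(=O)(=O)OC1=C(C)C[C@@H]2[C@H](O[Si](C)(C)C(C)(C)C)C(C)=CC[C@@H]2C1(C)C | intermediate
16 | (4aS,5S,8aS)-5-hydroxy-1,1,3,6-tetramethyl-1,4,4a,5,8,8a-hexahydronaphthalen-2-yl trifluoromethanesulfonate | FC(F)(F)S(=O)(=O)OC1=C(C)C[C@@H]2[C@H](O)C(C)=CC[C@@H]2C1(C)C | intermediate
17 | (4aS,5R,8aS)-5-[1-(2-nitrophenylsulfonyl)hydrazin-1-yl]-1,1,3,6-tetramethyl-1,4,4a,5,8,8a-hexahydronaphthalen-2-yl trifluoromethanesulfonate | FC(F)(F)S(=O)(=O)OC1=C(C)C[C@@H]2[C@@H](N(N)S(=O)(=O)c3ccccc3[N+](=O)[O-])C(C)=CC[C@@H]2C1(C)C | intermediate (not isolated)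
18 | (4aS,5R,8aS)-5-diazenyl-1,1,3,6-tetramethyl-1,4,4a,5,8,8a-hexahydronaphthalen-2-yl trifluoromethanesulfonate | FC(F)(F)S(=O)(=O)OC1=C(C)C[C@@H]2[C@@H](N=N)C(C)=CC[C@@H]2C1(C)C | intermediate (not isolated)
19 | (4aR,8aS)-1,1,3,6-tetramethyl-1,4,4a,7,8,8a-hexahydronaphthalen-2-yl trifluoromethanesulfonate | FC(F)(F)S(=O)(=O)OC1=C(C)C[C@@H]2C=C(C)CC[C@@H]2C1(C)C | intermediate
20 | geranyl acetate, (2E)-3,7-dimethylocta-2,6-dien-1-yl acetate | CC(=O)OC/C=C(\C)CCC=C(C)C | starting material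
21 | (2E)-5-(5,5-dimethyl-1,2,4-trioxolan-3-yl)-3-methylpent-2-en-1-yl acetate (ozonide) | CC(=O)OC/C=C(\C)CCC1OOC(C)(C)O1 | intermediate (not isolated)
22 | (2E)-3-methyl-6-oxohex-2-en-1-yl acetate | CC(=O)OC/C=C(\C)CCC=O | intermediate
23 | (4R)-4-benzyl-3-propanoyl-1,3-oxazolidin-2-one | CCC(=O)N1[C@H](Cc2ccccc2)COC1=O | starting material
24 | (Z)-dibutylboron enolate of 23 | C/C=C(\OB(CCCC)CCCC)N1[C@H](Cc2ccccc2)COC1=O | intermediate (not isolated)
25 | O-dibutylboryl aldolate of 26 | CC(=O)OC/C=C(\C)CC[C@H](OB(CCCC)CCCC)[C@@H](C)C(=O)N1[C@H](Cc2ccccc2)COC1=O | intermediate (not isolated)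
26 | (4R)-3-[(2R,3S,6E)-8-acetoxy-3-hydroxy-2,6-dimethyloct-6-enoyl]-4-benzyl-1,3-oxazolidin-2-one | CC(=O)OC/C=C(\C)CC[C@H](O)[C@@H](C)C(=O)N1[C@H](Cc2ccccc2)COC1=O | intermediate
27 | (2E,6S,7S)-6,8-dihydroxy-3,7-dimethyloct-2-en-1-yl acetate | CC(=O)OC/C=C(\C)CC[C@H](O)[C@@H](C)CO | intermediate
28 | (2E,6S,7S)-8-[(tert-butyldiphenylsilyl)oxy]-6-hydroxy-3,7-dimethyloct-2-en-1-yl acetate | CC(=O)OC/C=C(\C)CC[C@H](O)[C@@H](C)CO[Si](c1ccccc1)(c1ccccc1)C(C)(C)C | intermediate
29 | (2E,6S,7S)-8-[(tert-butyldiphenylsilyl)oxy]-3,7-dimethyl-6-[(methylsulfonyl)oxy]oct-2-en-1-yl acetate | CC(=O)OC/C=C(\C)CC[C@H](OS(C)(=O)=O)[C@@H](C)CO[Si](c1ccccc1)(c1ccccc1)C(C)(C)C | intermediate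
30 | (2S,3S,6E)-1-[(tert-butyldiphenylsilyl)oxy]-8-hydroxy-2,6-dimethyloct-6-en-3-yl methanesulfonate | OC/C=C(\C)CC[C@H](OS(C)(=O)=O)[C@@H](C)CO[Si](c1ccccc1)(c1ccccc1)C(C)(C)C | intermediate
31 | (2S,3S)-1-[(tert-butyldiphenylsilyl)oxy]-5-[(2R,3R)-3-(hydroxymethyl)-2-methyloxiran-2-yl]-2-methylpentan-3-yl methanesulfonate | OC[C@H]1O[C@]1(C)CC[C@H](OS(C)(=O)=O)[C@@H](C)CO[Si](c1ccccc1)(c1ccccc1)C(C)(C)C | intermediate
32 | (2S,3S,6S,7R)-1-[(tert-butyldiphenylsilyl)oxy]-6-hydroperoxy-7,8-dihydroxy-2,6-dimethyloctan-3-yl methanesulfonate | OC[C@@H](O)[C@@](C)(OO)CC[C@H](OS(C)(=O)=O)[C@@H](C)CO[Si](c1ccccc1)(c1ccccc1)C(C)(C)C | intermediate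
33 | (1R)-1-[(3S,6R)-6-{(2S)-1-[(tert-butyldiphenylsilyl)oxy]propan-2-yl}-3-methyl-1,2-dioxan-3-yl]ethane-1,2-diol | OC[C@@H](O)[C@]1(C)CC[C@@H](OO1)[C@@H](C)CO[Si](c1ccccc1)(c1ccccc1)C(C)(C)C | intermediate
34 | (3S,6R)-6-{(2S)-1-[(tert-butyldiphenylsilyl)oxy]propan-2-yl}-3-methyl-1,2-dioxane-3-carbaldehyde | O=C[C@]1(C)CC[C@@H](OO1)[C@@H](C)CO[Si](c1ccccc1)(c1ccccc1)C(C)(C)C | intermediate
35 | tert-butyl{(2S)-2-[(3R,6S)-6-ethenyl-6-methyl-1,2-dioxan-3-yl]propoxy}diphenylsilane | C=C[C@]1(C)CC[C@@H](OO1)[C@@H](C)CO[Si](c1ccccc1)(c1ccccc1)C(C)(C)C | intermediate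
36 | (2S)-2-[(3R,6S)-6-ethenyl-6-methyl-1,2-dioxan-3-yl]propan-1-ol | C=C[C@]1(C)CC[C@@H](OO1)[C@@H](C)CO | intermediate
37 | (2R)-2-[(3R,6S)-6-ethenyl-6-methyl-1,2-dioxan-3-yl]propanal | C=C[C@]1(C)CC[C@@H](OO1)[C@@H](C)C=O | intermediate (not isolated)
38 | (2R)-2-[(3R,6S)-6-ethenyl-6-methyl-1,2-dioxan-3-yl]propanoic acid | C=C[C@]1(C)CC[C@@H](OO1)[C@@H](C)C(=O)O | intermediate
39 | methyl (2R)-2-[(3R,6S)-6-ethenyl-6-methyl-1,2-dioxan-3-yl]propanoate | COC(=O)[C@H](C)[C@H]1CC[C@@](C)(C=C)OO1 | intermediate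
40 | methyl (2R)-2-[(3R,6R)-6-[2-(9-borabicyclo[3.3.1]nonan-9-yl)ethyl]-6-methyl-1,2-dioxan-3-yl]propanoate | COC(=O)[C@H](C)[C@H]1CC[C@@](C)(CCB2C3CCCC2CCC3)OO1 | intermediate (not isolated)
41 | methyl (2R)-2-[(3R,6R)-6-methyl-6-{2-[(4aR,8aS)-1,1,3,6-tetramethyl-1,4,4a,7,8,8a-hexahydronaphthalen-2-yl]ethyl}-1,2-dioxan-3-yl]propanoate | COC(=O)[C@H](C)[C@H]1CC[C@@](C)(CCC2=C(C)C[C@@H]3C=C(C)CC[C@@H]3C2(C)C)OO1 | target

**Step count and risk**

Total step count: 24. Longest linear sequence: 15 steps (steps 10–24, from geranyl acetate). The ring branch is 9 steps (1–3, 5–9, 24), with step 4 making the diene.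

The three steps most likely to fail:

Step 5. The donor-substituted dienone may be too weakly activated, so that cycloaddition at the neopentyl C17 is outrun by acid-induced loss of the silyl dienol ether or by dienone–phenol rearrangement, or facial control may be poor. The fallback sets out from diene 10 and moves the introduction of the C9 oxygen to after the cycloaddition. Purchased 2,4,4-trimethylcyclohex-2-en-1-one F1 is dehydrogenated with IBX (DMSO, 70 °C) to 2,4,4-trimethylcyclohexa-2,5-dien-1-one F2, whose unsubstituted enone alkene is a fully activated dienophile. The same catalysed cycloaddition with 10 should give the des-methoxy adduct F3. Nucleophilic epoxidation of the remaining enone (H2O2, LiOH, MeOH, 0 °C) gives epoxy ketone F4, Wharton transposition (N2H4·H2O, AcOH, MeOH) gives allylic alcohol F5, and Dess–Martin oxidation comes back to the route at enone 13.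

Step 24. The O–O bond may be cleaved by Pd(0), the arsine or the borane, the β-peroxy ester may open under the basic aqueous conditions, and oxidative addition at the hindered tetrasubstituted triflate may be slow. The fallback sets out from triflate 19 and aldehyde 34 and forms the chain by olefination, so that palladium is used only before the peroxide is present. Methoxycarbonylation of 19 (CO, MeOH, Pd(OAc)2, dppp, Et3N, DMF) gives methyl ester F6, DIBAL-H reduction gives allylic alcohol F7, CBr4/PPh3 gives allylic bromide F8 and PPh3 in MeCN gives phosphonium bromide F9. Its ylide (NaHMDS, THF, −78 °C) is condensed with 34 to diene F10 (either alkene geometry). Diimide (potassium azodicarboxylate, AcOH) should saturate only the disubstituted C7=C8 alkene to give silyl ether F11. Desilylation (TBAF, AcOH) to alcohol F12, TEMPO/PhI(OAc)2 oxidation to acid F13 and TMSCHN2 esterification come back to the route at 41.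

Step 9. The Mitsunobu displacement may fail at the hindered C13 carbinol, or SN2′ attack and elimination may give the untransposed alkene or a diene. The fallback sets out from alcohol 16 and reaches the same allylic diazene from a hydrazone. Dess–Martin oxidation gives enone F14 and condensation with TsNHNH2 gives tosylhydrazone F15. Catecholborane reduction (CHCl3, 0 °C) followed by NaOAc·3H2O at reflux (alkene-transposing hydrazone reduction) comes back to the route at 19.

**Further compounds**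

F1 | step 5 | 2,4,4-trimethylcyclohex-2-en-1-one | CC1=CC(C)(C)CCC1=O
F2 | step 5 | 2,4,4-trimethylcyclohexa-2,5-dien-1-one | CC1=CC(C)(C)C=CC1=O
F3 | step 5 | (4aS,8S,8aS)-8-[(tert-butyldimethylsilyl)oxy]-2,4,4,7-tetramethyl-4a,5,8,8a-tetrahydronaphthalen-1(4H)-one | C1=C(C)C(=O)[C@@H]2[C@H](O[Si](C)(C)C(C)(C)C)C(C)=CC[C@@H]2C1(C)C
F4 | step 5 | 2,3-epoxide of F3 (epoxide configuration not specified) | O=C1[C@@H]2[C@H](O[Si](C)(C)C(C)(C)C)C(C)=CC[C@@H]2C(C)(C)C2OC12C
F5 | step 5 | (4aS,5S,8aS)-5-[(tert-butyldimethylsilyl)oxy]-1,1,3,6-tetramethyl-1,2,4a,5,8,8a-hexahydronaphthalen-2-ol (C2 configuration not specified) | OC1C(C)=C[C@@H]2[C@H](O[Si](C)(C)C(C)(C)C)C(C)=CC[C@@H]2C1(C)C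
F6 | step 24 | methyl (4aR,8aS)-1,1,3,6-tetramethyl-1,4,4a,7,8,8a-hexahydronaphthalene-2-carboxylate | COC(=O)C1=C(C)C[C@@H]2C=C(C)CC[C@@H]2C1(C)C
F7 | step 24 | [(4aR,8aS)-1,1,3,6-tetramethyl-1,4,4a,7,8,8a-hexahydronaphthalen-2-yl]methanol | OCC1=C(C)C[C@@H]2C=C(C)CC[C@@H]2C1(C)C
F8 | step 24 | (4aR,8aS)-2-(bromomethyl)-1,1,3,6-tetramethyl-1,4,4a,7,8,8a-hexahydronaphthalene | BrCC1=C(C)C[C@@H]2C=C(C)CC[C@@H]2C1(C)C
F9 | step 24 | {[(4aR,8aS)-1,1,3,6-tetramethyl-1,4,4a,7,8,8a-hexahydronaphthalen-2-yl]methyl}triphenylphosphonium bromide | [Br-].c1ccccc1[P+](c1ccccc1)(c1ccccc1)CC1=C(C)C[C@@H]2C=C(C)CC[C@@H]2C1(C)C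
F10 | step 24 | tert-butyl{(2S)-2-[(3R,6S)-6-methyl-6-{2-[(4aR,8aS)-1,1,3,6-tetramethyl-1,4,4a,7,8,8a-hexahydronaphthalen-2-yl]ethenyl}-1,2-dioxan-3-yl]propoxy}diphenylsilane (alkene geometry not specified) | CC(C)(C)[Si](c1ccccc1)(c1ccccc1)OC[C@H](C)[C@H]1CC[C@@](C)(C=CC2=C(C)C[C@@H]3C=C(C)CC[C@@H]3C2(C)C)OO1
F11 | step 24 | tert-butyl{(2S)-2-[(3R,6R)-6-methyl-6-{2-[(4aR,8aS)-1,1,3,6-tetramethyl-1,4,4a,7,8,8a-hexahydronaphthalen-2-yl]ethyl}-1,2-dioxan-3-yl]propoxy}diphenylsilane | CC(C)(C)[Si](c1ccccc1)(c1ccccc1)OC[C@H](C)[C@H]1CC[C@@](C)(CCC2=C(C)C[C@@H]3C=C(C)CC[C@@H]3C2(C)C)OO1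
F12 | step 24 | (2S)-2-[(3R,6R)-6-methyl-6-{2-[(4aR,8aS)-1,1,3,6-tetramethyl-1,4,4a,7,8,8a-hexahydronaphthalen-2-yl]ethyl}-1,2-dioxan-3-yl]propan-1-ol | OC[C@H](C)[C@H]1CC[C@@](C)(CCC2=C(C)C[C@@H]3C=C(C)CC[C@@H]3C2(C)C)OO1
F13 | step 24 | (2R)-2-[(3R,6R)-6-methyl-6-{2-[(4aR,8aS)-1,1,3,6-tetramethyl-1,4,4a,7,8,8a-hexahydronaphthalen-2-yl]ethyl}-1,2-dioxan-3-yl]propanoic acid | OC(=O)[C@H](C)[C@H]1CC[C@@](C)(CCC2=C(C)C[C@@H]3C=C(C)CC[C@@H]3C2(C)C)OO1
F14 | step 9 | (4aS,8aS)-1,1,3,6-tetramethyl-5-oxo-1,4,4a,5,8,8a-hexahydronaphthalen-2-yl trifluoromethanesulfonate | FC(F)(F)S(=O)(=O)OC1=C(C)C[C@@H]2C(=O)C(C)=CC[C@@H]2C1(C)C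
F15 | step 9 | 4-methylbenzenesulfonylhydrazone of F14 | FC(F)(F)S(=O)(=O)OC1=C(C)C[C@@H]2C(=NNS(=O)(=O)c3ccc(C)cc3)C(C)=CC[C@@H]2C1(C)C
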